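Count the half-lives of the slowest drain first, then ask how much time the charge loses in reaching it.

| flask | starting material | time |
|---|---|---|
| violet | 1.5 M | 20 min |
| green | 1.5 M | 25 min |

    intermediate B → intermediate C (k1 = 0.186 s⁻¹)
    starting material ⇌ intermediate A (K2 = 3.3, k2 = 0.0106 s⁻¹)
    intermediate D ⇌ intermediate E (K3 = 0.64, k3 = 0.00338 s⁻¹)
    intermediate A → intermediate D (k4 = 0.00966 s⁻¹)
    intermediate E → product (k5 = 0.00523 s⁻¹)
    starting material ⇌ intermediate B (K6 = 42, k6 = 0.0136 s⁻¹)
    intermediate C → intermediate E (k7 = 0.00308 s⁻¹)

- which of these there is most of at the end, counted by the starting material in it, violet (product / intermediate D / intermediate E / intermediate C)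
- which of these there is most of at the end, counted by the starting material in it, green (product / intermediate D / intermediate E / intermediate C)
- amount of the one of these that there is most of at the end, in percent of the starting material charged, violet
- amount of the one of these that there is most of at the end, in percent of the starting material charged, green

Each step has one species on its left, so we reckon in fractions of the charge. Intermediates D and E exchange, and E leaks to product. Once their ratio has steadied, this pair falls at the smaller of its two rates, 0.00142 s⁻¹; the larger is 0.0125 s⁻¹. The time in which the steadied pair halves is the drain half-life, in the usual terms the relaxation half-life of the slow mode: 8.15 min. Violet runs 2.45 of these and green 3.07, so a bare drain leaves 18.3 % in violet and 11.9 % in green.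

The charge does not start in the pair, so each stage rescales that remainder. A feeding step multiplies it by its rate over its rate less the drain rate. Entry at intermediate D stretches it, while entry at intermediate E shrinks it. We set aside the ways back and the faster decays. The whole charge sent through intermediate C gives a factor 1.29, and through intermediate A a larger one, 1.40.

Reckoned so, those two routes give an estimated bracket on product: the ceiling is 76.5 % in violet and 84.6 % in green, the floor 74.4 % and 83.2 %. Tightening, the forward rates of its two steps send 56.2 % of the starting material towards intermediate B, which gives a blended factor 1.34. We then reckon product at 75.5 % in violet and 84.1 % in green, more than the rest together in each of these two reckonings.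

The forecast, 75.7 % in violet and 84 % in green, holding that “the slow mode controls the finish”, lies inside the estimated bracket of its own flask in each case.

The simulation gives product on top at 75.6 % in violet and product at 84.0 % in green. In green, the step from starting material to intermediate B had 92 % of its turnover up to 25.0 min behind it at 2.50 min, and at 12.5 min starting material stood at 0.00623 % and intermediate C at 7.76 %. In green, intermediate E went on to product while intermediate D fell from 25.9 % then to 10.9 % at 25.0 min. Violet's 24.4 % not yet product, reckoned on for a further 0.613 drain half-lives, comes to an estimated 16.0 %. Green holds 16.0 % not yet product at 25.0 min.

The rate constants are made up; the run is a simulation.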